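The 2,2-dimethyldihydropyran ring carries its ring oxygen and its benzylic CH2 ortho to each other on the phloroglucinol-type A ring, which makes it a latent ortho-quinone methide. Cutting the benzylic CH2–CH2 bond and the O–C(CH3)2 bond leaves this 1-oxadiene and isobutylene. The key step is a three-component annulation: symmetric 2,6-dihydroxy-4-methoxybenzaldehyde is hydroxymethylated with formaldehyde and loses water to the ortho-quinone methide. Isobutylene traps it in an inverse-demand hetero-Diels–Alder reaction that closes the chroman in one operation. The resulting salicylaldehyde is condensed with 6-hydroxybenzofuran-2(3H)-one to a 3-(2-hydroxyaryl)coumarin, and a copper(II)-mediated dehydrogenative C–O closure forms the furan ring of the coumestan.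

Key step: step 1

Remark: the target has no stereocentre and no stereogenic axis, so it is achiral and needs no enantiocontrol; compounds 1, 2 and 6 are taken as catalogue compounds.

Step 1
Reactants: 1 2,6-dihydroxy-4-methoxybenzaldehyde; 2 isobutylene (2-methylpropene)
Product: 5 7-hydroxy-5-methoxy-2,2-dimethylchroman-8-carbaldehyde, via hydroxymethyl phenol 3 (not isolated), via ortho-quinone methide 4 (not isolated)
Conditions: (CH2O)n (1.0 equiv), isobutylene (ca. 20 equiv, condensed in), NaOAc (0.3 equiv), AcOH, pressure vessel, 85 °C
Reagents that add atoms: paraformaldehyde (as formaldehyde) C=O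
Why: Acetate-buffered Knoevenagel-type hydroxymethylation of 1 at C3 (C3 and C5 are equivalent by symmetry, so no regiochemical choice arises) gives 3, which loses water to the ortho-quinone methide 4, a 1-oxadiene (O=C2–C3=CH2) made electron-poor by the neighbouring formyl group. 4 reacts with isobutylene in an inverse-electron-demand hetero-Diels–Alder reaction; the closest known reaction type is the three-component phenol/aldehyde/alkene chroman annulation, as practised with acylphloroglucinols and 1,1-disubstituted alkenes. The dihydropyran ring is closed by the intermolecular [4+2] cycloaddition itself, which forms the CH2–CH2 bond and the O–C(CH3)2 bond in one asynchronous concerted event and restores the aromatic ring. No stereocentre is created. The step needs orientation control (oxygen to the tertiary carbon), which the polarisation of both partners secures: the nucleophilic CH2 terminus of isobutylene bonds to the electrophilic exocyclic methylene and the developing tertiary cationic centre is captured by the carbonyl oxygen. It also needs mono-annulation and suppression of diarylmethane formation, secured by one equivalent of formaldehyde, by the remaining 7-OH of 5 being chelated to the aldehyde and therefore a poor quinone methide donor, and by the large excess of isobutylene in a non-phenoxide medium.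

Step 2
Reactants: 5 7-hydroxy-5-methoxy-2,2-dimethylchroman-8-carbaldehyde; 6 6-hydroxybenzofuran-2(3H)-one
Product: 8 9-(2,4-dihydroxyphenyl)-5-methoxy-2,2-dimethyl-3,4-dihydro-2H,8H-pyrano[2,3-f]chromen-8-one, via benzylidene benzofuranone 7 (not isolated)
Conditions: Et3N (3 equiv), 4 Å MS, MeCN, reflux
Reagents that add atoms: none
Why: Knoevenagel condensation of the acidic lactone CH2 of 6 with the aldehyde should give the benzylidene benzofuranone 7, whose neighbouring phenoxide attacks the strained aryl lactone carbonyl (translactonisation, the benzylidene-benzofuranone-to-coumarin ring transformation) to release the 2'-OH and give the conjugated coumarin, the single free OH ortho to the formyl group of 5 making the lactone closure unambiguous; no stereocentre is formed.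

Step 3
Reactants: 8 9-(2,4-dihydroxyphenyl)-5-methoxy-2,2-dimethyl-3,4-dihydro-2H,8H-pyrano[2,3-f]chromen-8-one
Product: 9 target CNP0304440.0, 9-hydroxy-3-methoxycoumestan with a 2,2-dimethyl-3,4-dihydro-2H-pyran ring fused through O at C1 and CH2 at C2 (coumestan numbering)
Conditions: Cu(OAc)2 (2.2 equiv), DMF, 120 °C, Ar
Reagents that add atoms: none
Why: Copper(II)-mediated intramolecular dehydrogenative C–O coupling (oxidative cyclisation of a 3-(2-hydroxyaryl)coumarin to a coumestan), in which the copper-bound 2'-phenoxide adds to C4 of the coumarin and two Cu(II) equivalents take up the two electrons so that the C3=C4 bond is re-formed inside the new furan ring, only the 2'-OH being able to reach C4 and the chroman CH2 groups being inert to Cu(OAc)2; no stereocentre is formed.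

Compound list
1 | 2,6-dihydroxy-4-methoxybenzaldehyde | COc1cc(O)c(C=O)c(O)c1 | starting material
2 | isobutylene (2-methylpropene) | CC(C)=C | starting material
3 | 2,6-dihydroxy-3-(hydroxymethyl)-4-methoxybenzaldehyde | COc1cc(O)c(C=O)c(O)c1CO | intermediate
4 | ortho-quinone methide, 2-hydroxy-4-methoxy-5-methylidene-6-oxocyclohexa-1,3-diene-1-carbaldehyde | COC1=CC(O)=C(C=O)C(=O)C1=C | intermediate
5 | 7-hydroxy-5-methoxy-2,2-dimethylchroman-8-carbaldehyde | COc1cc(O)c(C=O)c2OC(C)(C)CCc12 | intermediate
6 | 6-hydroxybenzofuran-2(3H)-one | O=C1Cc2ccc(O)cc2O1 | starting material
7 | (Z)-6-hydroxy-3-[(7-hydroxy-5-methoxy-2,2-dimethylchroman-8-yl)methylidene]benzofuran-2(3H)-one (drawn as the Z isomer that lactonises; E and Z should equilibrate under the base) | O=C1Oc2cc(O)ccc2/C1=C/c1c(O)cc(OC)c2CCC(C)(C)Oc12 | intermediate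
8 | 9-(2,4-dihydroxyphenyl)-5-methoxy-2,2-dimethyl-3,4-dihydro-2H,8H-pyrano[2,3-f]chromen-8-one | COc1cc2oc(=O)c(-c3ccc(O)cc3O)cc2c2OC(C)(C)CCc12 | intermediate
9 | target CNP0304440.0, 9-hydroxy-3-methoxycoumestan with a 2,2-dimethyl-3,4-dihydro-2H-pyran ring fused through O at C1 and CH2 at C2 | COc1cc2oc(=O)c3c4ccc(O)cc4oc3c2c2c1CCC(C)(C)O2 | target

Total step count: 3
Longest linear sequence: 3 steps (1 → 5 → 8 → 9)

Steps most likely to fail

Step 1. The quinone methide may be captured by a second molecule of the phenol instead of the alkene (methylene bridging), or a second annulation may follow on the remaining phenol. The fallback separates C–C bond formation from the cycloaddition. Setting out from 1, a Mannich reaction with aqueous formaldehyde and dimethylamine (EtOH, rt) should give the Mannich base 3-[(dimethylamino)methyl]-2,6-dihydroxy-4-methoxybenzaldehyde F1, which can be freed from doubly aminomethylated material before use. Slow thermolysis of F1 in toluene with a large excess of isobutylene (autoclave, 150 °C) should expel dimethylamine and release the same ortho-quinone methide 4 at a low stationary concentration. Its cycloaddition with 2 returns the route at 5.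

Step 3. The electron-rich phenol rings may be over-oxidised, or the closure may stall at low conversion. The fallback is a metal-free hydride-abstraction route. Setting out from 8, DDQ (1.1 equiv) in 1,4-dioxane at 40–60 °C should effect oxa-Michael ring closure followed by dehydrogenation and return the route directly at 9; no new compound arises (F0). The temperature is kept low so that the benzylic CH2 of the chroman is not dehydrogenated.

Step 2. Condensation of the hindered, electron-rich aldehyde may be incomplete, or the lactone partner may be opened and oligomerised by the base. The fallback is a Perkin–Oglialoro condensation. Setting out from 5, heating with 2,4-dihydroxyphenylacetic acid in Ac2O/Et3N (110 °C) should give the diacetate 9-(2,4-diacetoxyphenyl)-5-methoxy-2,2-dimethyl-3,4-dihydro-2H,8H-pyrano[2,3-f]chromen-8-one F2. Methanolysis of the two aryl acetates (HCl, MeOH, reflux) then returns the route at 8.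

Further compounds
F1 | step 1 | 3-[(dimethylamino)methyl]-2,6-dihydroxy-4-methoxybenzaldehyde | COc1cc(O)c(C=O)c(O)c1CN(C)C
F2 | step 2 | 9-(2,4-diacetoxyphenyl)-5-methoxy-2,2-dimethyl-3,4-dihydro-2H,8H-pyrano[2,3-f]chromen-8-one | COc1cc2oc(=O)c(-c3ccc(OC(C)=O)cc3OC(C)=O)cc2c2OC(C)(C)CCc12
F0 | step 3 | none | none
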